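The numbers of this flask are invented; no experiment stands behind them.

In a one-step world a substrate falls along a single exponential, and the exponent tells you what is left. I reckon this flask that way. Free catalyst takes up either mirror-image substrate into its intermediate (A from the left-handed, B from the right-handed). The coupling partner turns the intermediate into product and frees the catalyst, the added ligand parks catalyst as idle complex, and free catalyst slowly dies.

    free catalyst + left-handed substrate ⇌ catalyst intermediate A (K1 = 18 M⁻¹, k1 = 120 M⁻¹ s⁻¹)
    free catalyst + right-handed substrate ⇌ catalyst intermediate B (K2 = 21 M⁻¹, k2 = 31 M⁻¹ s⁻¹)
    coupling partner + catalyst intermediate A → free catalyst + left-handed product (k3 = 4.5 M⁻¹ s⁻¹)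
    coupling partner + catalyst intermediate B → free catalyst + right-handed product (k4 = 2.2 M⁻¹ s⁻¹)
    free catalyst → spent catalyst (k5 = 4.5 × 10⁻⁴ s⁻¹)
    coupling partner → decomposition product (k6 = 7.1 × 10⁻⁷ s⁻¹)
    free catalyst + added ligand ⇌ idle complex, settled at all times (K7 = 7500 M⁻¹)

- Thursday's: left-handed substrate 31 mM; coupling partner 62.0 mM; free catalyst 0.77 mM; added ligand 1.1 mM; right-handed substrate 31 mM; time 30 min
- Saturday's: left-handed substrate 31 mM; coupling partner 62.0 mM; free catalyst 1.2 mM; added ligand 1.1 mM; right-handed substrate 31 mM; time 30 min

- which of these there is most of at the end, counted by the substrate in it, Thursday's (left-handed substrate / right-handed substrate / right-handed product / left-handed product)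
- which of these there is most of at the end, counted by the substrate in it, Saturday's (left-handed substrate / right-handed substrate / right-handed product / left-handed product)
- the largest of these amounts at the end, in percent of the left-handed substrate and right-handed substrate together charged, Thursday's
- the largest of these amounts at the end, in percent of the left-handed substrate and right-handed substrate together charged, Saturday's

Both intermediates fall back faster than they go on: for A 6.67 s⁻¹ against 0.279 s⁻¹, for B 1.48 s⁻¹ against 0.136 s⁻¹. So each stays near balance with free catalyst and substrate. At the start, free catalyst and its intermediates together count 2.21 times the free catalyst. Balancing that against the ligand leaves a free share of 15.1% of the catalyst on Thursday and 19.1% on Saturday. I hold these shares steady, leaving out catalyst death, about 12.2% of Thursday's charge.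

Call the dose the exponent the right-handed substrate reaches with the partner at its charge: step 2's equilibrium constant, times step 4's rate constant, free catalyst, charged partner and time. It is 0.600 on Thursday and 1.18 on Saturday. The left-handed substrate takes that dose times the selectivity factor, 1.75.

Take two extremes, with amounts in percent of both substrates together. If the partner stays at its charge, Thursday ends with right-handed substrate 27.4% and left-handed product 32.5%. If it falls straight to nothing, its mean is half the charge, and Thursday gives 37.0% and 20.4%. So Thursday's leader changes between the extremes. Saturday's does not: even the second extreme gives product 32.2% against substrate 27.7%.

The real partner lies between. Its charge equals both substrates together, so the fraction left is about the mean of their two fractions. Replace its curve by the mean of start and end. A first pass at 75.0% of charge corrects this mean to 0.773 for Thursday and 0.656 for Saturday. I therefore commit to right-handed substrate at 31.4% on Thursday, and left-handed product at 37.1% on Saturday.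

The forecast names the same leaders with slightly different amounts: right-handed substrate at 33.2% on Thursday and left-handed product at 35.5% on Saturday, reasoning that “the roughly doubled free catalyst on Saturday pushes conversion past the crossover”.

The simulation gives right-handed substrate at 33.1% on Thursday and left-handed product at 35.6% on Saturday.

So the two recipes end with different leaders, and the same reckoning carries to a neighbour: Saturday's flask with 0.48 mM of free catalyst. Its free share is 12.7% and its dose 0.314, lower than Thursday's 0.600. With a mean partner of 0.863, that reckons to right-handed substrate 38.1% and left-handed product 18.9%. In the run, right-handed substrate leads the neighbour at 39.3%, with left-handed product at 17.7%.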